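The route rests on cutting ring A of the decalin (C1'–C2'–C3'–C4'–C4a'–C8a') at C1'–C2' and C3'–C4'. The feature used is that C2', with its methyl group and its exocyclic carbon, is the α-carbon of methacrolein and that C1' is a methyl-bearing diene terminus. One intermolecular Diels–Alder reaction therefore closes ring A, builds the quaternary centre C2' next to C1' with both methyls cis, and brings in the formyl carbon that later becomes C8 of the dioxabicyclooctanone. The precursor is an s-cis-locked bis-exocyclic diene, a 2-ethylidene-3-methylidene-4,4-dimethylcyclohexyl silyl ether, whose C8' stereocentre directs the dienophile.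

Key step: step 7

Numbering: primed locants are those of the octahydronaphthalene (C1' CHMe, C2' quaternary, C4a' ring-fusion CH, C5' CMe2, C8'=C8a'); ring B is the gem-dimethyl ring; unprimed locants are those of the 2,7-dioxabicyclo[3.2.1]octan-3-one (C1 acetal, C3 lactone carbonyl, C6 ester-bearing, C8 one-carbon bridge).

Remark on configuration: an outward methyl on a diene terminus ends on the face from which the dienophile arrives. Attack anti to the C8' silyl ether therefore gives C8'–O trans to the C1' methyl, so the diene must be (S) at C8'; an (R)-diene attacked anti would give the antipodal C1'/C2' pair. Its ethylidene is Z by the sequence rules once C8' bears oxygen (the same geometry as the E-enone 9). The diazene rearrangement needs C8'–O cis to the C1' methyl, so C8' is reset by oxidation (step 10) and oxazaborolidine reduction (step 20).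

Assumption: the sense of induction of the copper-catalysed boryl addition in step 2 is taken to follow the parent cyclohexenone; the ligand antipode is chosen so that (S)-4 results.

Step 1
Reactants: 1 2,2-dimethylcyclohexan-1-one
Product: 2 6,6-dimethylcyclohex-2-en-1-one
Conditions: Pd(OCOCF3)2 (5 mol %), DMSO (10 mol %), O2 (1 atm), AcOH, 80 °C
Reagents that add atoms: none
Why: Aerobic palladium-catalysed α,β-dehydrogenation (palladium enolate, β-hydride elimination) should give a single enone because only C6 carries α-hydrogens and the gem-dimethyl group excludes aromatisation.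

Step 2
Reactants: 2 6,6-dimethylcyclohex-2-en-1-one
Product: 4 (S)-5-hydroxy-2,2-dimethylcyclohexan-1-one, via boryl ketone 3 (not isolated)
Conditions: B2pin2 (1.1 equiv), CuCl (3 mol %), NaOtBu (3 mol %), (R)-1-[(S)-2-(diphenylphosphino)ferrocenyl]ethyldicyclohexylphosphine or its antipode (3 mol %), MeOH (2 equiv), THF, rt; then 30 % H2O2, pH 7 phosphate buffer, 0 °C
Reagents that add atoms: hydrogen peroxide, OO
Why: Copper-catalysed enantioselective conjugate borylation places boron on the β-carbon under ligand control, and buffered C–B oxidation with retention should give the (S)-carbinol, the future C8', without β-elimination.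

Step 3
Reactants: 4 (S)-5-hydroxy-2,2-dimethylcyclohexan-1-one
Product: 5 (S)-5-(tert-butyldimethylsilyloxy)-2,2-dimethylcyclohexan-1-one
Conditions: t-BuMe2SiCl (1.2 equiv), imidazole (2.5 equiv), DMF, rt
Reagents that add atoms: tert-butyldimethylsilyl chloride, CC(C)(C)[Si](C)(C)Cl
Why: Imidazole-mediated silylation of a secondary alcohol; the bulky ether is the later face-directing group.

Step 4
Reactants: 5 (S)-5-(tert-butyldimethylsilyloxy)-2,2-dimethylcyclohexan-1-one; 6 acetaldehyde
Product: 7 (3S)-3-(tert-butyldimethylsilyloxy)-2-(1-hydroxyethyl)-6,6-dimethylcyclohexan-1-one (diastereomer mixture at C2 and the carbinol carbon)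
Conditions: LDA (1.1 equiv), THF, −78 °C; then 6 (1.5 equiv), −78 °C, 15 min; sat. NH4Cl
Reagents that add atoms: none
Why: Kinetic lithium-enolate aldol addition; C6 of 5 is the only enolisable position and at −78 °C the enolate should add to the aldehyde faster than it expels the β-silyloxy group.

Step 5
Reactants: 7 (3S)-3-(tert-butyldimethylsilyloxy)-2-(1-hydroxyethyl)-6,6-dimethylcyclohexan-1-one
Product: 9 (S,E)-3-(tert-butyldimethylsilyloxy)-2-ethylidene-6,6-dimethylcyclohexan-1-one, via mesylate 8 (not isolated)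
Conditions: MsCl, Et3N, CH2Cl2, 0 °C; then DBU, rt
Reagents that add atoms: none
Why: Mesylation and E1cB elimination (aldol condensation completed); mesylate leaves far more readily than the ring silyloxy group, and the methyl should settle anti to the carbonyl, i.e. on the side of C8'.

Step 6
Reactants: 9 (S,E)-3-(tert-butyldimethylsilyloxy)-2-ethylidene-6,6-dimethylcyclohexan-1-one
Product: 10 tert-butyl{[(1S,2Z)-2-ethylidene-4,4-dimethyl-3-methylidenecyclohexyl]oxy}dimethylsilane (diene)
Conditions: Zn, CH2Br2, TiCl4, THF/CH2Cl2, 0 °C to rt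
Reagents that add atoms: dibromomethane, BrCBr
Why: Takai–Lombardo methylenation by a non-basic gem-dizinc/titanium reagent should convert the hindered, non-enolisable conjugated ketone into the exocyclic methylene without touching the alkene geometry or the silyl ether.

Step 7
Reactants: 10 tert-butyl{[(1S,2Z)-2-ethylidene-4,4-dimethyl-3-methylidenecyclohexyl]oxy}dimethylsilane; 11 methacrolein
Product: 12 (1R,2R,8S)-8-(tert-butyldimethylsilyloxy)-1,2,5,5-tetramethyl-1,2,3,4,5,6,7,8-octahydronaphthalene-2-carbaldehyde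
Conditions: Me2AlCl (1.2 equiv), 11 (3 equiv), CH2Cl2, −78 to −40 °C
Reagents that add atoms: none
Why: The enal, bound to aluminium through its carbonyl oxygen, adds to the s-cis-held diene in a concerted, asynchronous [4+2] cycloaddition whose leading bond joins the β-carbon to the unsubstituted terminus C4' (ortho rule), so that C2' ends next to the methyl-bearing C1'. The closest known reaction type is the Lewis-acid-promoted Diels–Alder reaction of 2-substituted acroleins with 1,2-dialkylidenecyclohexanes. Ring A closes as a six-membered carbocycle by suprafacial–suprafacial cycloaddition, C1'–C2' and C3'–C4' forming in one step and the C4a'=C8a' alkene being left behind. C1' and C2' are set relative to each other by the exo-formyl (endo-methyl) transition state, in which the outward C1' methyl and the endo C2' methyl finish cis; their absolute sense is set by C8', because allylic strain with the Z-methyl holds the silyloxy group pseudoaxial and the endo methyl of the dienophile must pass on the opposite face. The step needs ortho regiochemistry, exo-formyl selectivity and anti-silyloxy attack; these should be secured respectively by the methyl-bearing terminus, by the α-methyl group together with the bulk of the coordinated formyl group (which avoids the space under ring B), and by the pseudoaxial silyl ether.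

Step 8
Reactants: 12 (1R,2R,8S)-8-(tert-butyldimethylsilyloxy)-1,2,5,5-tetramethyl-1,2,3,4,5,6,7,8-octahydronaphthalene-2-carbaldehyde
Product: 13 (1'S,2'R,8'S)-8'-(tert-butyldimethylsilyloxy)-2'-(2-methoxyethenyl)-1',2',5',5'-tetramethyl-1',2',3',4',5',6',7',8'-octahydronaphthalene (E/Z mixture)
Conditions: MeOCH2PPh3Cl (2 equiv), KHMDS (1.9 equiv), THF, 0 °C; then 12, 0 °C to rt
Reagents that add atoms: (methoxymethyl)triphenylphosphonium chloride, COC[P+](c1ccccc1)(c1ccccc1)c1ccccc1.[Cl-]
Why: Wittig methoxymethylenation of a non-enolisable neopentyl aldehyde; the new carbon is C1 and the former formyl carbon becomes C8.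

Step 9
Reactants: 13 (silyl ether enol ether)
Product: 14 (1'S,2'R,8'S)-2'-(2-methoxyethenyl)-1',2',5',5'-tetramethyl-1',2',3',4',5',6',7',8'-octahydronaphthalen-8'-ol
Conditions: Bu4NF (1.5 equiv), THF, rt
Reagents that add atoms: none
Why: Fluoride desilylation under basic conditions, which the enol ether tolerates.

Step 10
Reactants: 14 (allylic alcohol)
Product: 15 (1'S,2'R)-2'-(2-methoxyethenyl)-1',2',5',5'-tetramethyl-2',3',4',5',6',7'-hexahydronaphthalen-8'(1'H)-one
Conditions: MnO2 (15 equiv), CH2Cl2, rt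
Reagents that add atoms: none
Why: Selective allylic oxidation; the resulting tetrasubstituted enone is a robust placeholder for C8' that cannot ionise in the acidic steps ahead.

Step 11
Reactants: 15 (enone enol ether)
Product: 16 2-[(1S,2S)-1,2,5,5-tetramethyl-8-oxo-1,2,3,4,5,6,7,8-octahydronaphthalen-2-yl]acetaldehyde
Conditions: 1 M HCl, THF, 0 °C to rt
Reagents that add atoms: water, O
Why: Acid hydrolysis of the enol ether completes the one-carbon homologation; cyclisation of the aldehyde onto the enone is disfavoured because it would place C8a' at a bridgehead alkene.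

Step 12
Reactants: 17 (R)-3-(benzyloxy)propane-1,2-diol
Product: 18 (S)-1-(benzyloxy)-2,3-bis(triethylsilyloxy)propane
Conditions: Et3SiCl (2.4 equiv), imidazole (4 equiv), CH2Cl2, 0 °C to rt
Reagents that add atoms: chlorotriethylsilane, CC[Si](Cl)(CC)CC
Why: Exhaustive silylation of the diol prepares the selective unmasking of the primary position.

Step 13
Reactants: 18 (S)-1-(benzyloxy)-2,3-bis(triethylsilyloxy)propane
Product: 19 (S)-3-(benzyloxy)-2-(triethylsilyloxy)propanal
Conditions: (COCl)2, DMSO, CH2Cl2, −78 to −30 °C; then Et3N, −78 °C to rt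
Reagents that add atoms: none
Why: Swern oxidation carried out directly on a primary triethylsilyl ether, which is cleaved by the chlorosulfonium salt and oxidised while the secondary silyl ether stays; no base-induced epimerisation is expected at low temperature.

Step 14
Reactants: 19 (S)-3-(benzyloxy)-2-(triethylsilyloxy)propanal; 20 ethyl 2-oxo-3-(triphenylphosphoranylidene)propanoate
Product: 21 ethyl (R,E)-6-(benzyloxy)-2-oxo-5-(triethylsilyloxy)hex-3-enoate
Conditions: 20 (1.2 equiv), PhMe, 60 °C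
Reagents that add atoms: none
Why: Wittig olefination with a keto-stabilised ylide should give the E-configured β,γ-unsaturated α-keto ester; its γ-carbon (the future C6) has no acidifying substituent.

Step 15
Reactants: 16 2-[(1S,2S)-1,2,5,5-tetramethyl-8-oxo-1,2,3,4,5,6,7,8-octahydronaphthalen-2-yl]acetaldehyde; 21 ethyl (R,E)-6-(benzyloxy)-2-oxo-5-(triethylsilyloxy)hex-3-enoate
Product: 22 ethyl (3R,4R)-4-[(1R)-2-(benzyloxy)-1-(triethylsilyloxy)ethyl]-2-hydroxy-3-[(1S,2R)-1,2,5,5-tetramethyl-8-oxo-1,2,3,4,5,6,7,8-octahydronaphthalen-2-yl]-3,4-dihydro-2H-pyran-6-carboxylate (3,4-trans, anomer mixture)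
Conditions: (R)-2-[diphenyl(trimethylsilyloxy)methyl]pyrrolidine (20 mol %), PhCO2H (20 mol %), 21 (1.2 equiv), PhMe, 0 °C to rt; aqueous work-up
Reagents that add atoms: none
Why: Amine-catalysed inverse-electron-demand hetero-Diels–Alder reaction (enamine Michael addition, then hemiacetal closure): the E-enamine of 16 reacts on the face away from the diphenyl(silyloxy)methyl group, which sets C8, and the syn topicity of the addition sets C5 trans to C8 on the new pyran, while C6 comes in from 17 and the hindered enone of the decalin stays out.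

Step 16
Reactants: 22 (lactol)
Product: 25 (1S,5R,6R,8R)-6-[(benzyloxy)methyl]-8-[(1S,2R)-1,2,5,5-tetramethyl-8-oxo-1,2,3,4,5,6,7,8-octahydronaphthalen-2-yl]-2,7-dioxabicyclo[3.2.1]octan-3-one, via silyl ether acid 23 (not isolated), via hydroxy acid 24 (not isolated)
Conditions: 30 % H2O2, NaHCO3, THF/H2O, 0 °C to rt; Na2SO3; then 1 M HCl, THF, rt; then PPTS, PhMe, 4 Å molecular sieves, 50 °C
Reagents that add atoms: hydrogen peroxide, OO; water, O
Why: Hydroperoxide adds to the keto group of the ring-opened α-keto ester and excises the ethoxycarbonyl carbon (oxidative decarboxylation of Baeyer–Villiger type) to leave the C3 acid, acid removes the triethylsilyl group, and the C6 hydroxyl, the C1 aldehyde and the C3 acid should condense to the bridged lactone acetal, in which C1 is fixed by the ring system.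

Step 17
Reactants: 25 (benzyl ether)
Product: 26 (1S,5R,6R,8R)-6-(hydroxymethyl)-8-[(1S,2R)-1,2,5,5-tetramethyl-8-oxo-1,2,3,4,5,6,7,8-octahydronaphthalen-2-yl]-2,7-dioxabicyclo[3.2.1]octan-3-one
Conditions: H2 (1 atm), Pd(OH)2/C, EtOAc, rt
Reagents that add atoms: none
Why: Neutral hydrogenolysis of the benzyl ether; the tetrasubstituted enone alkene and the lactone acetal should be untouched.

Step 18
Reactants: 26 (primary alcohol)
Product: 27 (1S,5R,6R,8R)-3-oxo-8-[(1S,2R)-1,2,5,5-tetramethyl-8-oxo-1,2,3,4,5,6,7,8-octahydronaphthalen-2-yl]-2,7-dioxabicyclo[3.2.1]octane-6-carboxylic acid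
Conditions: TEMPO (0.2 equiv), PhI(OAc)2 (2.5 equiv), MeCN/H2O 1:1, rt
Reagents that add atoms: water, O
Why: Oxoammonium-mediated oxidation of the primary alcohol through the aldehyde hydrate to the acid under near-neutral conditions; any epimerisation at C6 at the aldehyde stage would drift to the wanted exo isomer.

Step 19
Reactants: 27 (carboxylic acid)
Product: 28 methyl (1S,5R,6R,8R)-3-oxo-8-[(1S,2R)-1,2,5,5-tetramethyl-8-oxo-1,2,3,4,5,6,7,8-octahydronaphthalen-2-yl]-2,7-dioxabicyclo[3.2.1]octane-6-carboxylate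
Conditions: Me3SiCHN2, PhMe/MeOH 4:1, 0 °C
Reagents that add atoms: (trimethylsilyl)diazomethane, C[Si](C)(C)C=[N+]=[N-]
Why: Diazoalkane esterification without acid or base, so the lactone acetal and C6 are not disturbed.

Step 20
Reactants: 28 (enone methyl ester)
Product: 29 methyl (1S,5R,6R,8R)-8-[(1S,2R,8R)-8-hydroxy-1,2,5,5-tetramethyl-1,2,3,4,5,6,7,8-octahydronaphthalen-2-yl]-3-oxo-2,7-dioxabicyclo[3.2.1]octane-6-carboxylate
Conditions: (S)-1-methyl-3,3-diphenyltetrahydro-1H,3H-pyrrolo[1,2-c][1,3,2]oxazaborole (0.3 equiv), catecholborane (1.5 equiv), PhMe, −78 °C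
Reagents that add atoms: none
Why: Corey–Bakshi–Shibata 1,2-reduction with the alkene carbon C8a' as the large group; catalyst and substrate (hydride anti to the pseudoaxial C1' methyl) should agree and give the 8'R alcohol, cis to the C1' methyl, while lactone and ester survive at −78 °C.

Step 21
Reactants: 29 (allylic alcohol)
Product: 32 methyl (1S,5R,6R,8R)-3-oxo-8-[(1S,2R,4aS)-1,2,5,5-tetramethyl-1,2,3,4,4a,5,6,7-octahydronaphthalen-2-yl]-2,7-dioxabicyclo[3.2.1]octane-6-carboxylate (CNP0301564.1), via sulfonylhydrazine 30 (not isolated), via diazene 31 (not isolated)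
Conditions: 2-nitrobenzenesulfonohydrazide, PPh3, DEAD, THF, −30 °C, 2 h; then 23 °C
Reagents that add atoms: none
Why: Myers reductive 1,3-transposition: Mitsunobu displacement with inversion, loss of sulfinic acid, and retro-ene loss of N2 from the monoalkyl diazene, which hands hydrogen to C4a' on the face of the C–N bond (anti to the C1'/C2' methyls) and moves the alkene to C8'=C8a'.

Compound list
1 | 2,2-dimethylcyclohexan-1-one | CC1(C)CCCCC1=O | starting material
2 | 6,6-dimethylcyclohex-2-en-1-one | CC1(C)CCC=CC1=O | intermediate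
3 | (S)-2,2-dimethyl-5-(4,4,5,5-tetramethyl-1,3,2-dioxaborolan-2-yl)cyclohexan-1-one | O=C1C[C@@H](B2OC(C)(C)C(C)(C)O2)CCC1(C)C | intermediate (not isolated)
4 | (S)-5-hydroxy-2,2-dimethylcyclohexan-1-one | O=C1C[C@@H](O)CCC1(C)C | intermediate
5 | (S)-5-(tert-butyldimethylsilyloxy)-2,2-dimethylcyclohexan-1-one | O=C1C[C@@H](O[Si](C)(C)C(C)(C)C)CCC1(C)C | intermediate
6 | acetaldehyde | CC=O | starting material
7 | (3S)-3-(tert-butyldimethylsilyloxy)-2-(1-hydroxyethyl)-6,6-dimethylcyclohexan-1-one, diastereomer mixture | O=C1C(C(C)O)[C@@H](O[Si](C)(C)C(C)(C)C)CCC1(C)C | intermediate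
8 | methanesulfonate of 7 | O=C1C(C(C)OS(C)(=O)=O)[C@@H](O[Si](C)(C)C(C)(C)C)CCC1(C)C | intermediate (not isolated)
9 | (S,E)-3-(tert-butyldimethylsilyloxy)-2-ethylidene-6,6-dimethylcyclohexan-1-one | C/C=C1\[C@@H](O[Si](C)(C)C(C)(C)C)CCC(C)(C)C1=O | intermediate
10 | tert-butyl{[(1S,2Z)-2-ethylidene-4,4-dimethyl-3-methylidenecyclohexyl]oxy}dimethylsilane | C/C=C1\[C@@H](O[Si](C)(C)C(C)(C)C)CCC(C)(C)C1=C | intermediate
11 | methacrolein | CC(=C)C=O | starting material
12 | (1R,2R,8S)-8-(tert-butyldimethylsilyloxy)-1,2,5,5-tetramethyl-1,2,3,4,5,6,7,8-octahydronaphthalene-2-carbaldehyde | O=C[C@]1(C)CCC2=C([C@H]1C)[C@@H](O[Si](C)(C)C(C)(C)C)CCC2(C)C | intermediate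
13 | (1'S,2'R,8'S)-8'-(tert-butyldimethylsilyloxy)-2'-(2-methoxyethenyl)-1',2',5',5'-tetramethyl-1',2',3',4',5',6',7',8'-octahydronaphthalene, E/Z mixture | COC=C[C@]1(C)CCC2=C([C@H]1C)[C@@H](O[Si](C)(C)C(C)(C)C)CCC2(C)C | intermediate
14 | (1'S,2'R,8'S)-2'-(2-methoxyethenyl)-1',2',5',5'-tetramethyl-1',2',3',4',5',6',7',8'-octahydronaphthalen-8'-ol | COC=C[C@]1(C)CCC2=C([C@H]1C)[C@@H](O)CCC2(C)C | intermediate
15 | (1'S,2'R)-2'-(2-methoxyethenyl)-1',2',5',5'-tetramethyl-2',3',4',5',6',7'-hexahydronaphthalen-8'(1'H)-one | COC=C[C@]1(C)CCC2=C([C@H]1C)C(=O)CCC2(C)C | intermediate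
16 | 2-[(1S,2S)-1,2,5,5-tetramethyl-8-oxo-1,2,3,4,5,6,7,8-octahydronaphthalen-2-yl]acetaldehyde | O=CC[C@]1(C)CCC2=C([C@H]1C)C(=O)CCC2(C)C | intermediate
17 | (R)-3-(benzyloxy)propane-1,2-diol | OC[C@@H](O)COCc1ccccc1 | starting material
18 | (S)-1-(benzyloxy)-2,3-bis(triethylsilyloxy)propane | CC[Si](CC)(CC)OC[C@@H](O[Si](CC)(CC)CC)COCc1ccccc1 | intermediate
19 | (S)-3-(benzyloxy)-2-(triethylsilyloxy)propanal | O=C[C@@H](O[Si](CC)(CC)CC)COCc1ccccc1 | intermediate
20 | ethyl 2-oxo-3-(triphenylphosphoranylidene)propanoate | CCOC(=O)C(=O)C=P(c1ccccc1)(c1ccccc1)c1ccccc1 | starting material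
21 | ethyl (R,E)-6-(benzyloxy)-2-oxo-5-(triethylsilyloxy)hex-3-enoate | CCOC(=O)C(=O)/C=C/[C@@H](O[Si](CC)(CC)CC)COCc1ccccc1 | intermediate
22 | ethyl (3R,4R)-4-[(1R)-2-(benzyloxy)-1-(triethylsilyloxy)ethyl]-2-hydroxy-3-[(1S,2R)-1,2,5,5-tetramethyl-8-oxo-1,2,3,4,5,6,7,8-octahydronaphthalen-2-yl]-3,4-dihydro-2H-pyran-6-carboxylate, anomer mixture | CCOC(=O)C1=C[C@@H]([C@@H](O[Si](CC)(CC)CC)COCc2ccccc2)[C@@H](C(O)O1)[C@]3(C)CCC4=C([C@H]3C)C(=O)CCC4(C)C | intermediate
23 | (3R,4R)-3-[(1R)-2-(benzyloxy)-1-(triethylsilyloxy)ethyl]-5-oxo-4-[(1S,2R)-1,2,5,5-tetramethyl-8-oxo-1,2,3,4,5,6,7,8-octahydronaphthalen-2-yl]pentanoic acid | OC(=O)C[C@@H]([C@@H](O[Si](CC)(CC)CC)COCc1ccccc1)[C@@H](C=O)[C@]2(C)CCC3=C([C@H]2C)C(=O)CCC3(C)C | intermediate (not isolated)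
24 | (3R,4R)-3-[(1R)-2-(benzyloxy)-1-hydroxyethyl]-5-oxo-4-[(1S,2R)-1,2,5,5-tetramethyl-8-oxo-1,2,3,4,5,6,7,8-octahydronaphthalen-2-yl]pentanoic acid | OC(=O)C[C@@H]([C@@H](O)COCc1ccccc1)[C@@H](C=O)[C@]2(C)CCC3=C([C@H]2C)C(=O)CCC3(C)C | intermediate (not isolated)
25 | (1S,5R,6R,8R)-6-[(benzyloxy)methyl]-8-[(1S,2R)-1,2,5,5-tetramethyl-8-oxo-1,2,3,4,5,6,7,8-octahydronaphthalen-2-yl]-2,7-dioxabicyclo[3.2.1]octan-3-one | c1ccccc1COC[C@@H]2O[C@H]3OC(=O)C[C@@H]2[C@@H]3[C@]4(C)CCC5=C([C@H]4C)C(=O)CCC5(C)C | intermediate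
26 | (1S,5R,6R,8R)-6-(hydroxymethyl)-8-[(1S,2R)-1,2,5,5-tetramethyl-8-oxo-1,2,3,4,5,6,7,8-octahydronaphthalen-2-yl]-2,7-dioxabicyclo[3.2.1]octan-3-one | OC[C@@H]1O[C@H]2OC(=O)C[C@@H]1[C@@H]2[C@]3(C)CCC4=C([C@H]3C)C(=O)CCC4(C)C | intermediate
27 | (1S,5R,6R,8R)-3-oxo-8-[(1S,2R)-1,2,5,5-tetramethyl-8-oxo-1,2,3,4,5,6,7,8-octahydronaphthalen-2-yl]-2,7-dioxabicyclo[3.2.1]octane-6-carboxylic acid | OC(=O)[C@@H]1O[C@H]2OC(=O)C[C@@H]1[C@@H]2[C@]3(C)CCC4=C([C@H]3C)C(=O)CCC4(C)C | intermediate
28 | methyl (1S,5R,6R,8R)-3-oxo-8-[(1S,2R)-1,2,5,5-tetramethyl-8-oxo-1,2,3,4,5,6,7,8-octahydronaphthalen-2-yl]-2,7-dioxabicyclo[3.2.1]octane-6-carboxylate | COC(=O)[C@@H]1O[C@H]2OC(=O)C[C@@H]1[C@@H]2[C@]3(C)CCC4=C([C@H]3C)C(=O)CCC4(C)C | intermediate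
29 | methyl (1S,5R,6R,8R)-8-[(1S,2R,8R)-8-hydroxy-1,2,5,5-tetramethyl-1,2,3,4,5,6,7,8-octahydronaphthalen-2-yl]-3-oxo-2,7-dioxabicyclo[3.2.1]octane-6-carboxylate | COC(=O)[C@@H]1O[C@H]2OC(=O)C[C@@H]1[C@@H]2[C@]3(C)CCC4=C([C@H]3C)[C@H](O)CCC4(C)C | intermediate
30 | (8'S)-N-allylic N-(2-nitrophenylsulfonyl)hydrazine from 29 (C8' inverted) | COC(=O)[C@@H]1O[C@H]2OC(=O)C[C@@H]1[C@@H]2[C@]3(C)CCC4=C([C@H]3C)[C@@H](N(N)S(=O)(=O)c5ccccc5[N+](=O)[O-])CCC4(C)C | intermediate (not isolated)
31 | (8'S)-monoalkyl diazene from 30 | COC(=O)[C@@H]1O[C@H]2OC(=O)C[C@@H]1[C@@H]2[C@]3(C)CCC4=C([C@H]3C)[C@@H](N=N)CCC4(C)C | intermediate (not isolated)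
32 | methyl (1S,5R,6R,8R)-3-oxo-8-[(1S,2R,4aS)-1,2,5,5-tetramethyl-1,2,3,4,4a,5,6,7-octahydronaphthalen-2-yl]-2,7-dioxabicyclo[3.2.1]octane-6-carboxylate | COC(=O)[C@@H]1O[C@H]2OC(=O)C[C@@H]1[C@@H]2[C@]1(C)CC[C@@H]2C(=CCCC2(C)C)[C@H]1C | target

Total step count: 21 (steps 1–11 and 15–21 in the main line, steps 12–14 for the keto ester 21).
Longest linear sequence: 18 steps (1 → 16 → 32).

Steps most likely to fail

Step 7. The Lewis acid may ionise the allylic silyl ether or isomerise the diene, and exo-formyl and anti-silyloxy selectivity may be incomplete, which would give the C2' epimer or the antipodal C1'/C2' pair. Fallback: starting from diene 10, the cycloaddition is run without any acid, thermally, with methacrylonitrile (CC(=C)C#N, PhMe, BHT, sealed tube, about 130 °C). The small linear cyano group leaves the choice of face to the pseudoaxial silyl ether and the α-methyl group keeps the endo position. This gives (1S,2R,8S)-8-(tert-butyldimethylsilyloxy)-1,2,5,5-tetramethyl-1,2,3,4,5,6,7,8-octahydronaphthalene-2-carbonitrile F1. Reduction with i-Bu2AlH (PhMe, −78 °C) and hydrolysis of the imine returns to aldehyde 12.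

Step 15. Enamine formation and addition may be slow for the neopentyl-type aldehyde, and the γ-silyloxy centre of 21 may oppose the face chosen by the catalyst, eroding the trans selectivity. Fallback: starting from the E isomer of enol ether 15 and keto ester 21, the heterodiene is activated instead of the nucleophile. The catalyst is Cu(OTf)2 with 2,2'-(propane-2,2-diyl)bis[(4R)-4-tert-butyl-4,5-dihydrooxazole] or its antipode (CH2Cl2 or THF, −40 °C). The endo-selective hetero-Diels–Alder reaction gives ethyl (2S,3R,4R)-4-[(1R)-2-(benzyloxy)-1-(triethylsilyloxy)ethyl]-2-methoxy-3-[(1S,2R)-1,2,5,5-tetramethyl-8-oxo-1,2,3,4,5,6,7,8-octahydronaphthalen-2-yl]-3,4-dihydro-2H-pyran-6-carboxylate F2. Aqueous HCl then opens the acetal and enol ether and removes the silyl group, and the peroxide excision and dehydration of step 16 bring the material back at 25.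

Step 16. Peroxide may oxidise the free aldehyde, C8 may epimerise while the aldehyde is open, or the freed C6 hydroxyl may close onto the C3 acid as a five-membered lactone instead of onto C1. Fallback: starting from lactol 22, the oxolane ring is closed before any acid exists. PPTS in MeOH and then in PhMe removes the silyl group and should drive intramolecular transacetalisation to ethyl (1S,5R,6R,8R)-6-[(benzyloxy)methyl]-8-[(1S,2R)-1,2,5,5-tetramethyl-8-oxo-1,2,3,4,5,6,7,8-octahydronaphthalen-2-yl]-2,7-dioxabicyclo[3.2.1]oct-3-ene-3-carboxylate F3. LiOH (THF/H2O) gives the corresponding 2,7-dioxabicyclo[3.2.1]oct-3-ene-3-carboxylic acid F4. Dilute aqueous acid then opens only the enol ether (C1 stays as the oxolane lactol), H2O2 excises the carboxyl carbon, and dehydration with PPTS closes the lactone, returning at 25.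

Further compounds
F1 | step 7 | (1S,2R,8S)-8-(tert-butyldimethylsilyloxy)-1,2,5,5-tetramethyl-1,2,3,4,5,6,7,8-octahydronaphthalene-2-carbonitrile | N#C[C@]1(C)CCC2=C([C@H]1C)[C@@H](O[Si](C)(C)C(C)(C)C)CCC2(C)C
F2 | step 15 | ethyl (2S,3R,4R)-4-[(1R)-2-(benzyloxy)-1-(triethylsilyloxy)ethyl]-2-methoxy-3-[(1S,2R)-1,2,5,5-tetramethyl-8-oxo-1,2,3,4,5,6,7,8-octahydronaphthalen-2-yl]-3,4-dihydro-2H-pyran-6-carboxylate | CCOC(=O)C1=C[C@@H]([C@@H](O[Si](CC)(CC)CC)COCc2ccccc2)[C@@H]([C@@H](OC)O1)[C@]3(C)CCC4=C([C@H]3C)C(=O)CCC4(C)C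
F3 | step 16 | ethyl (1S,5R,6R,8R)-6-[(benzyloxy)methyl]-8-[(1S,2R)-1,2,5,5-tetramethyl-8-oxo-1,2,3,4,5,6,7,8-octahydronaphthalen-2-yl]-2,7-dioxabicyclo[3.2.1]oct-3-ene-3-carboxylate | CCOC(=O)C1=C[C@H]2[C@H](COCc3ccccc3)O[C@@H](O1)[C@H]2[C@]4(C)CCC5=C([C@H]4C)C(=O)CCC5(C)C
F4 | step 16 | (1S,5R,6R,8R)-6-[(benzyloxy)methyl]-8-[(1S,2R)-1,2,5,5-tetramethyl-8-oxo-1,2,3,4,5,6,7,8-octahydronaphthalen-2-yl]-2,7-dioxabicyclo[3.2.1]oct-3-ene-3-carboxylic acid | OC(=O)C1=C[C@H]2[C@H](COCc3ccccc3)O[C@@H](O1)[C@H]2[C@]4(C)CCC5=C([C@H]4C)C(=O)CCC5(C)C
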